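The runs are calculated for substances that don't exist; scatter was added.

70.7% of the substrate is the mean product read in the north flask from 5.00 h to 15.0 h, and the reckoning below starts from that stand.

the same everywhere: free catalyst 60 µM

|  | substrate | reagent | capture agent | remark | time |
|---|---|---|---|---|---|
| north | 30 mM | 24 mM | 1.5 mM | the very flask that is asked about, followed so far |  |
| south | 15 mM | 24 mM | 1.5 mM | run made earlier |  |
| flask | 30 mM | 24.0 mM | 1.50 mM |  | 20 h |

- north (time / h: product / %): 2.50: 68.6; 5.00: 71.2; 6.00: 70.1; 10.0: 70.6; 12.0: 70.6; 15.0: 70.9
- south (time / min: product / %): 3.00: 8.3; 6.00: 17.9; 10.0: 26.1; 15.0: 35.2; 20.0: 43.4; 25.0: 49.8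

(readings scatter by 0.5 percentage points)

- red: at 20 h add free catalyst, 100% of the amount charged, then wait 20 h
- grey: change nothing and wait 20 h more
- teal: at 20 h add reagent, 100% of the amount charged, then wait 20 h
- amber: at 20 h take out 90% of the product then present, then wait 20 h

- what is taken out of product is counted as made
- additions bring no volume worth counting

- product, in percent of the substrate first charged, at 20 h
- the option that brings most further product ("none" if no option brings more than 2 percentage points) (red / grey / teal / amber / none)
- product present, with what was taken out counted in, in percent of the substrate first charged, after grey
- product present, with what was taken out counted in, in percent of the substrate first charged, after amber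

The north flask can be built up one process at a time. With the main step on its own, taken as reagent and substrate giving product one to one, the charges allow

cap = [reagent] / [substrate] = 80.0%

so reagent is the limiting reagent. Slowness does not account for the stand: the south flask reaches 49.8% in 25.0 min, while the stand in the north flask lasts 10.0 h, much longer. Yet the stand lies 9.3 percentage points below the cap, with 2.80 mM of reagent unused.

The next process is a loss of catalyst, which this reckoning assumes, since no run tests it against an equilibrium. Each catalyst then delivers, on average, a fixed number of rounds:

N = plateau × [substrate] / [free catalyst] = 353

N, the product made per catalyst charged, is the turnover number.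

The rest is a small correction to a large flow, a leak of 0.283% per round. Suppose capture agent takes the catalyst, one for one. It then loses 4.00% of its charge, so [capture agent] stays near its charge, the leak stays steady, and N is taken as inversely proportional to [capture agent].

On this reckoning grey, teal and amber return no catalyst, so the north flask stays at 70.7%. Red adds 60 µM of free catalyst, good for

N × [free catalyst] = 21.2 mM

which is more than the 2.80 mM of reagent unused. On this reckoning red therefore reaches the cap, a gain of 9.3 points over the stand.

The forecast gives 70.6% now, red as best, 70.6% after grey and 70.6% after amber, but a gain of 2.7 points from red where this reckoning has 9.3 points, holding that “a by-product first fills the capture agent”.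

The flask gives 71.2% at 20 h. Option red is best and brings 8.5 points, while grey brings 0 points, teal 0 points and amber 0 points. The product, with what was taken out counted in, stands at 71.2% after grey and 71.2% after amber.

    reagent + free catalyst → catalyst intermediate A (k = 1100 M⁻¹ s⁻¹)
    substrate + catalyst intermediate A → catalyst intermediate B (k = 11.0 M⁻¹ s⁻¹)
    catalyst intermediate B → free catalyst + product (k = 0.890 s⁻¹)
    catalyst intermediate B + capture agent → trapped intermediate (k = 1.70 M⁻¹ s⁻¹)

At 20.0 h the flask holds 100% of its catalyst as trapped intermediate, with capture agent at 96.0% of its charge. With 71.2% in place of the stand, N for the flask is 356. For the neighbour charged with 6.0 mM of capture agent, the reckoning puts N at 88.3, so that its 60 µM of free catalyst is reckoned to make 5.30 mM, or 17.7% of the substrate. That neighbour holds 100% trapped intermediate and 99.0% capture agent, and its product stands at 17.5% at 20.0 h.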